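**Plan**
- The retrosynthesis cuts C7–C8 (aldol), C14=C15 (Wittig) and C10–Br (bromine for silicon), then the ring bond C9–C10 of the cyclopentenone (C8–C12) by alkyne hydroacylation, and last the two C12–CH2 bonds back to a silylpropiolate ester.
- The enabling feature: C12 carries two CH2–C arms, C8–C9 inside the ring and C13–C14 of the octenyl chain, which are identical at the CH2CHO level, plus the two-carbon unit C11–C10 as an alkyne. The ring is therefore hidden in an achiral 3-alkynylpentanedial.
- Forward: double allylation of the propiolate, silylation and ozonolysis give the dialdehyde; rhodium closes the only ring; bromine replaces silicon at C10; a Z-Wittig builds C13–C20; an anti aldol joins the C1–C7 Z-enal at C8; acetylation and desilylation finish.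
- Stereochemistry: C12 comes from the chiral rhodium catalyst choosing one of two enantiotopic aldehyde arms. C8 and C7 come from the substrate-controlled aldol (attack anti to the C12 carbon chain, chair transition state of the ring-locked (E)-enolate). Both Z-alkenes come from lithium-free Wittig reactions.

Key step: step 4

Assumption: the sense of induction of the rhodium/Tol-BINAP catalyst on this substrate cannot be derived from a model, so the (R)-ligand is written and its antipode is used unchanged if the first run gives the (R)-carbinol.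

**Step 1**
Reactants: 1 ethyl 3-(trimethylsilyl)prop-2-ynoate; 2 allylmagnesium bromide (two equivalents are consumed, one per allyl group)
Product: 4 4-[(trimethylsilyl)ethynyl]hepta-1,6-dien-4-ol, via alkynyl ketone 3 (not isolated)
Conditions: allylmagnesium bromide (2.3 equiv), Et2O, −78 → 0 °C; aq. NH4Cl
Reagents that add atoms: allylmagnesium bromide (second equivalent, which adds to ketone 3 and supplies the second allyl group), C=CC[Mg]Br
Why: Double Grignard addition to an ester, in which the first equivalent displaces ethoxide to give ketone 3 and the second adds to that more reactive ketone at once, each allyl group being delivered 1,2 through a cyclic six-membered allyl transfer and not in a conjugate sense; the carbinol carbon bears two identical allyl groups and is not a stereocentre.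

**Step 2**
Reactants: 4 4-[(trimethylsilyl)ethynyl]hepta-1,6-dien-4-ol
Product: 5 triethyl({4-[(trimethylsilyl)ethynyl]hepta-1,6-dien-4-yl}oxy)silane
Conditions: Et3SiOTf (1.3 equiv), 2,6-lutidine (2 equiv), CH2Cl2, −78 → 0 °C
Reagents that add atoms: triethylsilyl trifluoromethanesulfonate, CC[Si](CC)(CC)OS(=O)(=O)C(F)(F)F
Why: Silylation of a hindered tertiary propargylic alcohol with a silyl triflate and a non-nucleophilic base is standard, and the triethylsilyl ether is chosen to survive ozonolysis, ylide and amide bases and to leave with fluoride at the end.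

**Step 3**
Reactants: 5 triethyl({4-[(trimethylsilyl)ethynyl]hepta-1,6-dien-4-yl}oxy)silane
Product: 7 3-(triethylsilyloxy)-3-[(trimethylsilyl)ethynyl]pentanedial, via bis-ozonide 6 (not isolated)
Conditions: O3, CH2Cl2, −78 °C, Sudan red 7B end point; PPh3, −78 °C → rt; used at once
Reagents that add atoms: ozone, [O-][O+]=O
Why: Ozonolysis with reductive work-up, in which the two terminal alkenes react far faster than the silyl-capped alkyne, the dye marks the end point, and the neutral aprotic phosphine work-up spares the silyl ether and avoids β-elimination of the silyloxy group from the achiral dialdehyde.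

**Step 4**
Reactants: 7 3-(triethylsilyloxy)-3-[(trimethylsilyl)ethynyl]pentanedial
Product: 8 2-[(1S)-4-oxo-1-(triethylsilyloxy)-3-(trimethylsilyl)cyclopent-2-en-1-yl]acetaldehyde
Conditions: [Rh(cod)2]BF4 (5 mol%), (R)-Tol-BINAP (5 mol%), activated under H2 then Ar, CH2Cl2, rt
Reagents that add atoms: none
Why: One formyl C–H bond of 7 adds oxidatively to the cationic monovalent rhodium–bisphosphine complex to give an acyl hydride of trivalent rhodium, net trans addition of Rh–H across the tethered alkyne gives a six-membered acyl(alkenyl)rhodacycle, and C–C reductive elimination forms C9–C10 and releases the enone. The closest known reaction type is the rhodium-catalysed trans-hydroacylation of 4-alkynals to cyclopentenones, also established in enantioselective form for 3-alkoxy-4-alkynals (kinetic resolution, and desymmetrisation of aldehydes carrying two enantiotopic alkynes); here the same reaction must choose between two enantiotopic formylmethyl arms, for which no direct model substrate is claimed. The cyclopentenone closes in a formal 5-endo-dig sense, the ring bond arising by reductive elimination from the six-membered metallacycle. C12 becomes a stereocentre in this step and its configuration is set by the chiral bisphosphine alone, which decides which CH2CHO arm undergoes C–H insertion. The step needs enantiotopic-group selection, five- over four-membered closure (cis-hydroacylation to an alkylidenecyclobutanone is the known side path of 4-alkynals) and hydroacylation over decarbonylation; the C12 oxygen that can bind rhodium beside the reacting arm, the chelating bisphosphine and the mild temperature are relied on for these. The silyl cap ends on C10 as the marker for bromine, and the unused arm remains as the C13–C14 aldehyde.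

**Step 5**
Reactants: 8 2-[(1S)-4-oxo-1-(triethylsilyloxy)-3-(trimethylsilyl)cyclopent-2-en-1-yl]acetaldehyde
Product: 10 2-[(1S)-3-bromo-4-oxo-1-(triethylsilyloxy)cyclopent-2-en-1-yl]acetaldehyde, via dibromide 9 (not isolated)
Conditions: Br2 (1.05 equiv), solid NaHCO3, CH2Cl2, −78 → 0 °C; aq. Na2S2O3/NaHCO3
Reagents that add atoms: bromine, BrBr
Why: Bromodesilylation of a vinylsilane by addition–elimination, in which bromine adds to the C10=C11 bond (the only alkene present) and the β-bromo-α-silyl ketone loses bromotrimethylsilane to place bromine exactly where silicon was; low temperature and the bicarbonate buffer keep the enolisable aldehyde and the silyl ether out of acid-catalysed side reactions, and C12 is untouched.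

**Step 6**
Reactants: 10 2-[(1S)-3-bromo-4-oxo-1-(triethylsilyloxy)cyclopent-2-en-1-yl]acetaldehyde; 11 hexyltriphenylphosphonium bromide
Product: 13 (4S)-2-bromo-4-[(2Z)-oct-2-en-1-yl]-4-(triethylsilyloxy)cyclopent-2-en-1-one, via ylide 12 (not isolated)
Conditions: 11, NaN(SiMe3)2, THF, 0 °C; ylide added slowly to 10 (1.05 equiv ylide), −78 → −40 °C; aq. NH4Cl
Reagents that add atoms: none
Why: Wittig reaction of a lithium-free non-stabilised ylide, whose kinetic cis-oxaphosphetane gives the 14Z alkene, and which at −78 °C under inverse addition takes the aldehyde far faster than it attacks or enolises the conjugated bromoenone.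

**Step 7**
Reactants: 14 (4-carboxybutyl)triphenylphosphonium bromide; 15 (tert-butyldimethylsilyloxy)acetaldehyde
Product: 17 (5Z)-7-(tert-butyldimethylsilyloxy)hept-5-enoic acid, via carboxylate ylide 16 (not isolated)
Conditions: 14, NaN(SiMe3)2 (2.1 equiv), THF, 0 °C; 15, −78 °C → rt; 1 M HCl to pH 4
Reagents that add atoms: none
Why: Wittig reaction of the non-stabilised carboxylate ylide long used for cis-alkenoic acid chains, giving the 5Z alkene under lithium-free kinetic control with the α-silyloxy aldehyde.

**Step 8**
Reactants: 17 (5Z)-7-(tert-butyldimethylsilyloxy)hept-5-enoic acid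
Product: 18 methyl (5Z)-7-hydroxyhept-5-enoate
Conditions: HCl (cat., 1.25 M in MeOH), MeOH, rt
Reagents that add atoms: methanol, CO
Why: Fischer esterification and acid-catalysed methanolysis of the primary silyl ether run together in methanolic HCl, conditions under which the isolated Z-alkene does not isomerise.

**Step 9**
Reactants: 18 methyl (5Z)-7-hydroxyhept-5-enoate
Product: 19 methyl (5Z)-7-oxohept-5-enoate
Conditions: TEMPO (10 mol%), PhI(OAc)2 (1.1 equiv), CH2Cl2, rt; short silica plug, used at once
Reagents that add atoms: none
Why: Nitroxyl-catalysed oxidation of a primary allylic alcohol stops at the aldehyde under nearly neutral conditions and is a standard way to obtain Z-enals without isomerisation to the E-enal.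

**Step 10**
Reactants: 13 (4S)-2-bromo-4-[(2Z)-oct-2-en-1-yl]-4-(triethylsilyloxy)cyclopent-2-en-1-one; 19 methyl (5Z)-7-oxohept-5-enoate
Product: 21 methyl (5Z,7S)-7-[(1R,2S)-4-bromo-2-[(2Z)-oct-2-en-1-yl]-5-oxo-2-(triethylsilyloxy)cyclopent-3-en-1-yl]-7-hydroxyhept-5-enoate, via lithium dienolate 20 (not isolated)
Conditions: LiN(iPr)2 (1.1 equiv), THF, −78 °C; 19 (1.3 equiv), −78 °C, short contact; sat. aq. NH4Cl at −78 °C
Reagents that add atoms: none
Why: Kinetic lithium aldol addition of the ring-locked (E)-dienolate formed at C8, in which the closed chair transition state with the alkenyl group of 19 equatorial should give the anti (7S,8R) relationship and the aldehyde should approach C8 on the face of the silyloxy group, anti to the C12 carbon chain that branches next to the ring and is the better σ-donor; the dienolate cannot expel the C12 silyloxy group because that would form a cyclopentadienone, and 1,2-addition to the enal is the kinetic path at −78 °C.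

**Step 11**
Reactants: 21 methyl (5Z,7S)-7-[(1R,2S)-4-bromo-2-[(2Z)-oct-2-en-1-yl]-5-oxo-2-(triethylsilyloxy)cyclopent-3-en-1-yl]-7-hydroxyhept-5-enoate
Product: 22 methyl (5Z,7S)-7-acetoxy-7-[(1R,2S)-4-bromo-2-[(2Z)-oct-2-en-1-yl]-5-oxo-2-(triethylsilyloxy)cyclopent-3-en-1-yl]hept-5-enoate
Conditions: Ac2O, pyridine, CH2Cl2, 0 °C (no 4-dimethylaminopyridine)
Reagents that add atoms: acetic anhydride, CC(=O)OC(C)=O
Why: Acetylation of the secondary allylic alcohol with anhydride and the weak base pyridine at 0 °C proceeds with retention at C7 and leaves C8 alone, the stronger acyl-transfer bases being avoided because they would promote loss of acetic acid across C7–C8.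

**Step 12**
Reactants: 22 methyl (5Z,7S)-7-acetoxy-7-[(1R,2S)-4-bromo-2-[(2Z)-oct-2-en-1-yl]-5-oxo-2-(triethylsilyloxy)cyclopent-3-en-1-yl]hept-5-enoate
Product: 23 methyl (5Z,7S)-7-acetoxy-7-[(1R,2S)-4-bromo-2-hydroxy-2-[(2Z)-oct-2-en-1-yl]-5-oxocyclopent-3-en-1-yl]hept-5-enoate
Conditions: HF·pyridine, THF, 0 °C → rt; aq. NaHCO3 at 0 °C
Reagents that add atoms: none
Why: Fluoride-mediated cleavage of the tertiary triethylsilyl ether in a mildly acidic medium frees the C12 hydroxyl without touching the acetate, the methyl ester, the bromoenone or the base-sensitive C8 centre, and no stereocentre is affected.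

**Compound list**
1 | ethyl 3-(trimethylsilyl)prop-2-ynoate | CCOC(=O)C#C[Si](C)(C)C | starting material
2 | allylmagnesium bromide | C=CC[Mg]Br | starting material
3 | 1-(trimethylsilyl)hex-5-en-1-yn-3-one | C=CCC(=O)C#C[Si](C)(C)C | intermediate
4 | 4-[(trimethylsilyl)ethynyl]hepta-1,6-dien-4-ol | C=CCC(O)(CC=C)C#C[Si](C)(C)C | intermediate
5 | triethyl({4-[(trimethylsilyl)ethynyl]hepta-1,6-dien-4-yl}oxy)silane | C=CCC(CC=C)(O[Si](CC)(CC)CC)C#C[Si](C)(C)C | intermediate
6 | triethyl({1,3-bis(1,2,4-trioxolan-3-yl)-2-[(trimethylsilyl)ethynyl]propan-2-yl}oxy)silane (bis-ozonide; mixture of diastereomers) | CC[Si](CC)(CC)OC(CC1OOCO1)(CC1OOCO1)C#C[Si](C)(C)C | intermediate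
7 | 3-(triethylsilyloxy)-3-[(trimethylsilyl)ethynyl]pentanedial | O=CCC(CC=O)(O[Si](CC)(CC)CC)C#C[Si](C)(C)C | intermediate
8 | 2-[(1S)-4-oxo-1-(triethylsilyloxy)-3-(trimethylsilyl)cyclopent-2-en-1-yl]acetaldehyde | O=CC[C@@]1(O[Si](CC)(CC)CC)C=C([Si](C)(C)C)C(=O)C1 | intermediate
9 | 2-[(1S)-2,3-dibromo-4-oxo-1-(triethylsilyloxy)-3-(trimethylsilyl)cyclopentyl]acetaldehyde (configuration at the two CBr carbons not assigned) | O=CC[C@@]1(O[Si](CC)(CC)CC)C(Br)C(Br)([Si](C)(C)C)C(=O)C1 | intermediate
10 | 2-[(1S)-3-bromo-4-oxo-1-(triethylsilyloxy)cyclopent-2-en-1-yl]acetaldehyde | O=CC[C@@]1(O[Si](CC)(CC)CC)C=C(Br)C(=O)C1 | intermediate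
11 | hexyltriphenylphosphonium bromide | CCCCCC[P+](c1ccccc1)(c1ccccc1)c1ccccc1.[Br-] | starting material
12 | hexylidenetriphenylphosphorane | CCCCCC=P(c1ccccc1)(c1ccccc1)c1ccccc1 | intermediate
13 | (4S)-2-bromo-4-[(2Z)-oct-2-en-1-yl]-4-(triethylsilyloxy)cyclopent-2-en-1-one | CCCCC/C=C\C[C@@]1(O[Si](CC)(CC)CC)C=C(Br)C(=O)C1 | intermediate
14 | (4-carboxybutyl)triphenylphosphonium bromide | OC(=O)CCCC[P+](c1ccccc1)(c1ccccc1)c1ccccc1.[Br-] | starting material
15 | (tert-butyldimethylsilyloxy)acetaldehyde | CC(C)(C)[Si](C)(C)OCC=O | starting material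
16 | sodium 5-(triphenylphosphoranylidene)pentanoate | [Na+].[O-]C(=O)CCCC=P(c1ccccc1)(c1ccccc1)c1ccccc1 | intermediate
17 | (5Z)-7-(tert-butyldimethylsilyloxy)hept-5-enoic acid | CC(C)(C)[Si](C)(C)OC/C=C\CCCC(=O)O | intermediate
18 | methyl (5Z)-7-hydroxyhept-5-enoate | OC/C=C\CCCC(=O)OC | intermediate
19 | methyl (5Z)-7-oxohept-5-enoate | O=C/C=C\CCCC(=O)OC | intermediate
20 | lithium (3S)-5-bromo-3-[(2Z)-oct-2-en-1-yl]-3-(triethylsilyloxy)cyclopenta-1,4-dien-1-olate | CCCCC/C=C\C[C@@]1(O[Si](CC)(CC)CC)C=C(Br)C(O[Li])=C1 | intermediate
21 | methyl (5Z,7S)-7-[(1R,2S)-4-bromo-2-[(2Z)-oct-2-en-1-yl]-5-oxo-2-(triethylsilyloxy)cyclopent-3-en-1-yl]-7-hydroxyhept-5-enoate | CCCCC/C=C\C[C@@]1(O[Si](CC)(CC)CC)C=C(Br)C(=O)[C@@H]1[C@H](/C=C\CCCC(=O)OC)O | intermediate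
22 | methyl (5Z,7S)-7-acetoxy-7-[(1R,2S)-4-bromo-2-[(2Z)-oct-2-en-1-yl]-5-oxo-2-(triethylsilyloxy)cyclopent-3-en-1-yl]hept-5-enoate | CCCCC/C=C\C[C@@]1(O[Si](CC)(CC)CC)C=C(Br)C(=O)[C@@H]1[C@H](/C=C\CCCC(=O)OC)OC(C)=O | intermediate
23 | methyl (5Z,7S)-7-acetoxy-7-[(1R,2S)-4-bromo-2-hydroxy-2-[(2Z)-oct-2-en-1-yl]-5-oxocyclopent-3-en-1-yl]hept-5-enoate | CCCCC/C=C\C[C@@]1(O)C=C(Br)C(=O)[C@@H]1[C@H](/C=C\CCCC(=O)OC)OC(C)=O | target

**Count**
Total: 12 steps. Longest linear sequence: 9 steps (steps 1–6 and 10–12); the C1–C7 aldehyde takes 3 steps (7–9).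

**Steps most likely to fail**

Step 4. The catalyst may discriminate poorly between the two formylmethyl arms, the second aldehyde may divert rhodium into decarbonylation or four-membered ring closure, or the silyl-capped alkyne may insert sluggishly. The fallback sets out from 5 and uses only the established kinetic resolution of 3-alkoxy-4-alkynals. Ozonolysis of 5 interrupted after about one equivalent of ozone (PPh3 work-up, 5 recovered and recycled) would give racemic 3-(triethylsilyloxy)-3-[(trimethylsilyl)ethynyl]hex-5-enal F1. Hydroacylation of F1 with [Rh(cod)2]BF4 and i-Pr-DuPHOS (ligand hand chosen so that the (S)-aldehyde cyclises) would give (4S)-4-(prop-2-en-1-yl)-4-(triethylsilyloxy)-2-(trimethylsilyl)cyclopent-2-en-1-one F2, separated from the unreacted enantiomer of F1. Ozonolysis of the electron-rich allyl group of F2 (O3, CH2Cl2, −78 °C, dye end point; PPh3), faster than attack on the electron-poor ring alkene, returns to the route at 8.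

Step 10. The loose lithium chair may give poor anti/syn discrimination at C7, the facial preference at C8 may be incomplete, and the Z-enal may isomerise or be consumed by proton transfer. The fallback sets out from 13 and replaces the lithium enolate by a boron enolate. Soft enolisation with dicyclohexylboron chloride and triethylamine in Et2O would give the dicyclohexylboron dienolate of 13 F3. Its short B–O bonds tighten the chair, which should sharpen the anti preference and make the aldehyde feel the C12 substituents more strongly. Addition of 19 at −78 °C gives the dicyclohexylborinate of 21 F4, and buffered oxidative work-up (H2O2, MeOH, pH 7, 0 °C) returns to the route at 21.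

Step 11. Base-induced loss of acetic acid across C7–C8 (E1cB through the C8 enolate, driven by formation of the cross-conjugated dienone) may accompany acetylation or purification. The fallback sets out from 13 and removes the amine-base acetylation of an isolated aldol. The aldol addition is run as in step 10 through 20, but the lithium alkoxide of 21 F5 is not protonated and is trapped in the same flask with acetic anhydride at −78 °C before a cold NH4Cl quench. This returns to the route at 22.

**Further compounds**
F1 | step 4 | 3-(triethylsilyloxy)-3-[(trimethylsilyl)ethynyl]hex-5-enal (racemic) | C=CCC(CC=O)(O[Si](CC)(CC)CC)C#C[Si](C)(C)C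
F2 | step 4 | (4S)-4-(prop-2-en-1-yl)-4-(triethylsilyloxy)-2-(trimethylsilyl)cyclopent-2-en-1-one | C=CC[C@@]1(O[Si](CC)(CC)CC)C=C([Si](C)(C)C)C(=O)C1
F3 | step 10 | dicyclohexylboron dienolate of 13 | CCCCC/C=C\C[C@@]1(O[Si](CC)(CC)CC)C=C(Br)C(OB(C2CCCCC2)C2CCCCC2)=C1
F4 | step 10 | dicyclohexylborinate of 21 | CCCCC/C=C\C[C@@]1(O[Si](CC)(CC)CC)C=C(Br)C(=O)[C@@H]1[C@H](/C=C\CCCC(=O)OC)OB(C1CCCCC1)C1CCCCC1
F5 | step 11 | lithium alkoxide of 21 | CCCCC/C=C\C[C@@]1(O[Si](CC)(CC)CC)C=C(Br)C(=O)[C@@H]1[C@H](/C=C\CCCC(=O)OC)O[Li]
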